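**Plan**

1. Side-chain carbons are numbered C1' (the CH2 on the ring) to C36'. Retrosynthetic cuts, in order: (a) the two quinone C=O groups go back to a 1,4-dimethoxynaphthalene; (b) the C19'–C20' bond is cut into the Z-alkenyl iodide 20 (arene plus C1'–C19') and the primary boronic ester 23 (C20'–C36'); (c) C18'=C19', C16'–C17' and C16'–O go back to the prenyl end of 15; (d) C1'–C2' and C3'–CH3 go back to alkyne 13, AlMe3 and benzylic chloride 4; (e) C8'–C9' and C5'–C6' go back to two Grignard couplings around a chiral C4 unit.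
2. Forward chain assembly: 6 + butynyl Grignard gives 9; 9 + citronellyl bromide gives 12, then 13; carboalumination and benzylation give 15; SeO2 oxidation, bromide, two-carbon aldehyde and Stork–Zhao olefination give 20; geranylgeraniol gives 23; the Zweifel union gives 27; oxidation gives 28. No ring is formed in the route; the naphthalene comes from menadione.
3. Stereochemistry: C7' comes from (R)-3-bromo-2-methylpropan-1-ol and C11' from (R)-citronellyl bromide, and neither centre is ever a reaction site. 2'E comes from syn-methylalumination, 14'E from E-selective SeO2 oxidation of the prenyl end, 18'E from the Z-iodide through the stereoinvertive Zweifel sequence, and 22'E, 26'E, 30'E from geranylgeraniol.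
4. Enabling feature: C19' is the methyl-bearing sp2 carbon of a trisubstituted olefin whose partner C18' bears H, and C20' is a plain primary CH2 two atoms from the next olefin (C22'=C23'). C19' can therefore be the boron-bound carbon of an alkenyl boronate complex and C20' the only carbon ligand able to migrate, so one 1,2-metallate shift with anti elimination makes the C19'–C20' bond and the 18'E geometry together. The quinone ring (ring carbons C1–C4 with the two carbonyls) cannot face an organolithium and is held at the hydroquinone dimethyl ether oxidation level until the last step.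

Key step: step 14

Remark: the two methyl-bearing centres have the spatial arrangement of natural phytol; by the CIP rules they are 7'R and 11'S in the target and in all arene-bearing intermediates, and the descriptors of the small precursors differ only because substituent priorities change. The enantiomeric purity is that of commercial 5 and 10.

**Route**

Step 1
Reactants: 1 menadione (2-methylnaphthalene-1,4-dione)
Product: 3 1,4-dimethoxy-2-methylnaphthalene, via menadiol 2 (not isolated)
Conditions: Na2S2O4, Bu4NBr (cat.), THF/H2O, rt; then KOH, Me2SO4, rt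
Reagents that add atoms: dimethyl sulfate, COS(=O)(=O)OC
Why: Dithionite should reduce the quinone to the hydroquinone, whose phenoxides are O-methylated under phase-transfer conditions (reductive methylation, Williamson ether synthesis).

Step 2
Reactants: 3 1,4-dimethoxy-2-methylnaphthalene
Product: 4 2-(chloromethyl)-1,4-dimethoxy-3-methylnaphthalene
Conditions: (CH2O)n, conc. HCl, AcOH, 70 °C
Reagents that add atoms: formaldehyde (used as paraformaldehyde), C=O; hydrogen chloride, Cl
Why: Blanc chloromethylation (electrophilic aromatic substitution) should attack the only unsubstituted carbon of the electron-rich dimethoxy ring, C3, which lies ortho to a methoxy group.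

Step 3
Reactants: 5 (2R)-3-bromo-2-methylpropan-1-ol
Product: 6 (2R)-1-bromo-3-chloro-2-methylpropane
Conditions: NCS, PPh3, CH2Cl2, 0 °C to rt
Reagents that add atoms: N-chlorosuccinimide, O=C1CCC(=O)N1Cl
Why: Appel-type chlorination should convert the primary alcohol into the chloride under neutral conditions without touching the stereocentre or the C–Br bond.

Step 4
Reactants: 6 (2R)-1-bromo-3-chloro-2-methylpropane; 7 (4-bromobut-1-yn-1-yl)trimethylsilane
Product: 9 [(6S)-7-chloro-6-methylhept-1-yn-1-yl]trimethylsilane, via butynyl Grignard reagent 8 (not isolated)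
Conditions: 7, Mg, THF, 40 °C; then 6, Li2CuCl4 (3 mol%), THF, −20 °C to rt
Reagents that add atoms: none
Why: The Li2CuCl4-catalysed Grignard–alkyl halide coupling (Kochi-type sp3–sp3 coupling) should take place at the primary C–Br bond and leave the C–Cl bond, and the stereocentre is not a reaction site.

Step 5
Reactants: 9 [(6S)-7-chloro-6-methylhept-1-yn-1-yl]trimethylsilane; 10 (6R)-8-bromo-2,6-dimethyloct-2-ene ((R)-citronellyl bromide)
Product: 12 trimethyl[(6R,10S)-6,10,14-trimethylpentadec-13-en-1-yn-1-yl]silane, via alkylmagnesium chloride 11 (not isolated)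
Conditions: 9, Mg, THF, reflux; then 10, Li2CuCl4 (3 mol%), THF, −10 °C to rt
Reagents that add atoms: none
Why: The chloride spared in step 4 now serves as the Grignard precursor, and the same copper-catalysed sp3–sp3 coupling with the primary bromide should join the two pieces with both stereocentres carried over unchanged from 9 and 10.

Step 6
Reactants: 12 trimethyl[(6R,10S)-6,10,14-trimethylpentadec-13-en-1-yn-1-yl]silane
Product: 13 (6R,10S)-6,10,14-trimethylpentadec-13-en-1-yne
Conditions: K2CO3, MeOH/THF, rt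
Reagents that add atoms: none
Why: Base-mediated methanolysis of the alkynyl C–Si bond (protodesilylation) should free the terminal alkyne.

Step 7
Reactants: 13 (6R,10S)-6,10,14-trimethylpentadec-13-en-1-yne; 4 2-(chloromethyl)-1,4-dimethoxy-3-methylnaphthalene
Product: 15 1,4-dimethoxy-2-methyl-3-[(2E,7R,11S)-3,7,11,15-tetramethylhexadeca-2,14-dien-1-yl]naphthalene, via alkenylalane 14 (not isolated)
Conditions: AlMe3 (2 equiv), Cp2ZrCl2 (0.25 equiv), ClCH2CH2Cl, 0 °C to rt; volatiles removed, THF; then 4, NiCl2(PPh3)2 (3 mol%) reduced with n-BuLi (6 mol%) to zerovalent nickel, rt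
Reagents that add atoms: trimethylaluminium, C[Al](C)C
Why: Negishi zirconium-catalysed methylalumination adds CH3 and aluminium syn with aluminium on the terminal carbon, which should fix the 2E olefin, and the alkenylalane is then benzylated with retention by nickel-catalysed cross-coupling while the remote trisubstituted olefin stays inert.

Step 8
Reactants: 15 1,4-dimethoxy-2-methyl-3-[(2E,7R,11S)-3,7,11,15-tetramethylhexadeca-2,14-dien-1-yl]naphthalene
Product: 16 (2E,6S,10R,14E)-16-(1,4-dimethoxy-3-methylnaphthalen-2-yl)-2,6,10,14-tetramethylhexadeca-2,14-dien-1-ol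
Conditions: SeO2 (0.3 equiv), t-BuOOH (3 equiv), salicylic acid (0.1 equiv), CH2Cl2, 0 °C to rt
Reagents that add atoms: tert-butyl hydroperoxide (terminal oxidant that supplies the oxygen), CC(C)(C)OO; selenium dioxide (catalytic oxygen carrier), O=[Se]=O
Why: Catalytic SeO2 allylic oxidation (ene reaction followed by [2,3]-sigmatropic shift) should go to the E-methyl group of the unhindered terminal gem-dimethyl olefin in preference to the internal olefin and give the E allylic alcohol.

Step 9
Reactants: 16 (2E,6S,10R,14E)-16-(1,4-dimethoxy-3-methylnaphthalen-2-yl)-2,6,10,14-tetramethylhexadeca-2,14-dien-1-ol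
Product: 17 2-[(2E,7R,11S,14E)-16-bromo-3,7,11,15-tetramethylhexadeca-2,14-dien-1-yl]-1,4-dimethoxy-3-methylnaphthalene
Conditions: PBr3 (0.4 equiv), Et2O, −10 °C
Reagents that add atoms: phosphorus tribromide, BrP(Br)Br
Why: PBr3 should convert the primary allylic alcohol into the bromide by SN2 displacement at low temperature with the olefin geometry kept.

Step 10
Reactants: 17 2-[(2E,7R,11S,14E)-16-bromo-3,7,11,15-tetramethylhexadeca-2,14-dien-1-yl]-1,4-dimethoxy-3-methylnaphthalene
Product: 19 (4E,8S,12R,16E)-18-(1,4-dimethoxy-3-methylnaphthalen-2-yl)-4,8,12,16-tetramethyloctadeca-4,16-dienal, via N-cyclohexylimine 18 (not isolated)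
Conditions: N-ethylidenecyclohexanamine, LDA, THF, −78 °C; 17, −78 to 0 °C; then aq. oxalic acid, rt
Reagents that add atoms: N-ethylidenecyclohexanamine, CC=NC1CCCCC1; water, O
Why: Alkylation of the lithiated acetaldehyde imine (Stork metalloenamine alkylation) with the primary allylic bromide should proceed by SN2, and mild acid hydrolysis of the imine releases the two-carbon-extended aldehyde.

Step 11
Reactants: 19 (4E,8S,12R,16E)-18-(1,4-dimethoxy-3-methylnaphthalen-2-yl)-4,8,12,16-tetramethyloctadeca-4,16-dienal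
Product: 20 2-[(2E,7R,11S,14E,18Z)-19-iodo-3,7,11,15-tetramethylicosa-2,14,18-trien-1-yl]-1,4-dimethoxy-3-methylnaphthalene
Conditions: EtPPh3I, n-BuLi, THF, rt; I2, −78 °C; NaHMDS, −20 °C; 19, −78 to −20 °C
Reagents that add atoms: ethyltriphenylphosphonium iodide, CC[P+](c1ccccc1)(c1ccccc1)c1ccccc1.[I-]; iodine, II
Why: The Stork–Zhao olefination with the alpha-iodo ylide should give the Z-2-iodo-2-alkene (iodine cis to the chain) under kinetic Wittig control.

Step 12
Reactants: 21 geranylgeraniol ((2E,6E,10E)-3,7,11,15-tetramethylhexadeca-2,6,10,14-tetraen-1-ol)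
Product: 22 (2E,6E,10E)-1-bromo-3,7,11,15-tetramethylhexadeca-2,6,10,14-tetraene
Conditions: PBr3 (0.4 equiv), Et2O, −10 °C
Reagents that add atoms: phosphorus tribromide, BrP(Br)Br
Why: SN2 bromination of the primary allylic alcohol with PBr3 should keep the three E olefins.

Step 13
Reactants: 22 (2E,6E,10E)-1-bromo-3,7,11,15-tetramethylhexadeca-2,6,10,14-tetraene
Product: 23 4,4,5,5-tetramethyl-2-[(3E,7E,11E)-4,8,12,16-tetramethylheptadeca-3,7,11,15-tetraen-1-yl]-1,3,2-dioxaborolane
Conditions: CH2(Bpin)2 (1.3 equiv), NaOt-Bu (1.5 equiv), THF, 0 °C to rt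
Reagents that add atoms: bis[(pinacolato)boryl]methane, CC1(C)OB(CB2OC(C)(C)C(C)(C)O2)OC1(C)C
Why: Alkoxide-promoted deborylative alkylation of the geminal bis(boronate) generates an alpha-boryl carbanion that should displace the primary allylic bromide by SN2 and give the one-carbon-homologated primary boronic ester.

Step 14
Reactants: 20 2-[(2E,7R,11S,14E,18Z)-19-iodo-3,7,11,15-tetramethylicosa-2,14,18-trien-1-yl]-1,4-dimethoxy-3-methylnaphthalene; 23 4,4,5,5-tetramethyl-2-[(3E,7E,11E)-4,8,12,16-tetramethylheptadeca-3,7,11,15-tetraen-1-yl]-1,3,2-dioxaborolane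
Product: 27 1,4-dimethoxy-2-methyl-3-[(2E,7R,11S,14E,18E,22E,26E,30E)-3,7,11,15,19,23,27,31,35-nonamethylhexatriaconta-2,14,18,22,26,30,34-heptaen-1-yl]naphthalene, via alkenyllithium 24 (not isolated), via boronate complex 25 (not isolated), via iodo boronic ester 26 (not isolated)
Conditions: 20, t-BuLi (2.0 equiv), Et2O/THF, −78 °C; 23 (1.2 equiv), −78 °C, 30 min; I2 (1.2 equiv), THF, −78 °C; NaOMe (3 equiv), MeOH, −78 °C to rt
Reagents that add atoms: none
Why: Iodine–lithium exchange on 20 should give the configurationally stable alkenyllithium 24 (lithium cis to C17'), which adds to the boron of 23 to form the boronate complex 25; iodine then attacks the electron-rich C18'=C19' olefin of 25, the primary C20' alkyl group migrates from boron to C19' anti to the new C–I bond (1,2-metallate rearrangement) to give 26, and methoxide triggers anti elimination of boron and iodine. The closest known reaction type is the Zweifel olefination of pinacol boronic esters with alkenyllithiums, including alpha-methyl alkenyllithiums that give trisubstituted olefins. No ring is closed. No stereocentre from this step remains in the product, because the two transient centres C18' and C19' of 26 are removed in the elimination; the element that is set is the C18'=C19' geometry, which becomes E because anti migration followed by anti elimination inverts the Z geometry of 20, so both face isomers of 26 converge on the same olefin. The step needs iodine to attack one olefin out of seven in the presence of an electron-rich arene, which the anionic boronate secures because only that olefin is activated, and it needs C20' alone to migrate, which is secured because the other two boron substituents are the pinacol oxygens. The stereocentres C7' and C11' and the remaining olefins take no part.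

Step 15
Reactants: 27 1,4-dimethoxy-2-methyl-3-[(2E,7R,11S,14E,18E,22E,26E,30E)-3,7,11,15,19,23,27,31,35-nonamethylhexatriaconta-2,14,18,22,26,30,34-heptaen-1-yl]naphthalene
Product: 28 2-methyl-3-[(2E,7R,11S,14E,18E,22E,26E,30E)-3,7,11,15,19,23,27,31,35-nonamethylhexatriaconta-2,14,18,22,26,30,34-heptaen-1-yl]naphthalene-1,4-dione
Conditions: (NH4)2Ce(NO3)6 (2.5 equiv), MeCN/CH2Cl2/H2O, 0 °C
Reagents that add atoms: water, O
Why: Oxidative demethylation with ceric ammonium nitrate should convert the para-dimethoxyarene into the para-quinone through the arene radical cation and attack of water, while isolated trisubstituted olefins are not oxidised under these conditions.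

**Compound list**

1 | menadione (2-methylnaphthalene-1,4-dione) | CC1=CC(=O)c2ccccc2C1=O | starting material
2 | menadiol (2-methylnaphthalene-1,4-diol) | Cc1cc(O)c2ccccc2c1O | intermediate
3 | 1,4-dimethoxy-2-methylnaphthalene | COc1cc(C)c(OC)c2ccccc12 | intermediate
4 | 2-(chloromethyl)-1,4-dimethoxy-3-methylnaphthalene | COc1c(CCl)c(C)c(OC)c2ccccc12 | intermediate
5 | (2R)-3-bromo-2-methylpropan-1-ol | OC[C@@H](C)CBr | starting material
6 | (2R)-1-bromo-3-chloro-2-methylpropane | ClC[C@@H](C)CBr | intermediate
7 | (4-bromobut-1-yn-1-yl)trimethylsilane | C[Si](C)(C)C#CCCBr | starting material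
8 | [4-(trimethylsilyl)but-3-yn-1-yl]magnesium bromide | C[Si](C)(C)C#CCC[Mg]Br | intermediate
9 | [(6S)-7-chloro-6-methylhept-1-yn-1-yl]trimethylsilane | ClC[C@@H](C)CCCC#C[Si](C)(C)C | intermediate
10 | (6R)-8-bromo-2,6-dimethyloct-2-ene ((R)-citronellyl bromide) | CC(C)=CCC[C@@H](C)CCBr | starting material
11 | chlorido[(2S)-2-methyl-7-(trimethylsilyl)hept-6-yn-1-yl]magnesium | Cl[Mg]C[C@@H](C)CCCC#C[Si](C)(C)C | intermediate
12 | trimethyl[(6R,10S)-6,10,14-trimethylpentadec-13-en-1-yn-1-yl]silane | CC(C)=CCC[C@@H](C)CCC[C@@H](C)CCCC#C[Si](C)(C)C | intermediate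
13 | (6R,10S)-6,10,14-trimethylpentadec-13-en-1-yne | CC(C)=CCC[C@@H](C)CCC[C@@H](C)CCCC#C | intermediate
14 | dimethyl[(1E,6R,10S)-2,6,10,14-tetramethylpentadeca-1,13-dien-1-yl]alumane | CC(C)=CCC[C@@H](C)CCC[C@@H](C)CCC/C(C)=C/[Al](C)C | intermediate
15 | 1,4-dimethoxy-2-methyl-3-[(2E,7R,11S)-3,7,11,15-tetramethylhexadeca-2,14-dien-1-yl]naphthalene | CC(C)=CCC[C@@H](C)CCC[C@@H](C)CCC/C(C)=C/Cc1c(C)c(OC)c2ccccc2c1OC | intermediate
16 | (2E,6S,10R,14E)-16-(1,4-dimethoxy-3-methylnaphthalen-2-yl)-2,6,10,14-tetramethylhexadeca-2,14-dien-1-ol | OC/C(C)=C/CC[C@@H](C)CCC[C@@H](C)CCC/C(C)=C/Cc1c(C)c(OC)c2ccccc2c1OC | intermediate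
17 | 2-[(2E,7R,11S,14E)-16-bromo-3,7,11,15-tetramethylhexadeca-2,14-dien-1-yl]-1,4-dimethoxy-3-methylnaphthalene | BrC/C(C)=C/CC[C@@H](C)CCC[C@@H](C)CCC/C(C)=C/Cc1c(C)c(OC)c2ccccc2c1OC | intermediate
18 | (4E,8S,12R,16E)-N-cyclohexyl-18-(1,4-dimethoxy-3-methylnaphthalen-2-yl)-4,8,12,16-tetramethyloctadeca-4,16-dien-1-imine | C1CCCCC1N=CCC/C(C)=C/CC[C@@H](C)CCC[C@@H](C)CCC/C(C)=C/Cc2c(C)c(OC)c3ccccc3c2OC | intermediate
19 | (4E,8S,12R,16E)-18-(1,4-dimethoxy-3-methylnaphthalen-2-yl)-4,8,12,16-tetramethyloctadeca-4,16-dienal | O=CCC/C(C)=C/CC[C@@H](C)CCC[C@@H](C)CCC/C(C)=C/Cc1c(C)c(OC)c2ccccc2c1OC | intermediate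
20 | 2-[(2E,7R,11S,14E,18Z)-19-iodo-3,7,11,15-tetramethylicosa-2,14,18-trien-1-yl]-1,4-dimethoxy-3-methylnaphthalene | C/C(I)=C/CC/C(C)=C/CC[C@@H](C)CCC[C@@H](C)CCC/C(C)=C/Cc1c(C)c(OC)c2ccccc2c1OC | intermediate
21 | geranylgeraniol, (2E,6E,10E)-3,7,11,15-tetramethylhexadeca-2,6,10,14-tetraen-1-ol | CC(C)=CCC/C(C)=C/CC/C(C)=C/CC/C(C)=C/CO | starting material
22 | (2E,6E,10E)-1-bromo-3,7,11,15-tetramethylhexadeca-2,6,10,14-tetraene | CC(C)=CCC/C(C)=C/CC/C(C)=C/CC/C(C)=C/CBr | intermediate
23 | 4,4,5,5-tetramethyl-2-[(3E,7E,11E)-4,8,12,16-tetramethylheptadeca-3,7,11,15-tetraen-1-yl]-1,3,2-dioxaborolane | CC(C)=CCC/C(C)=C/CC/C(C)=C/CC/C(C)=C/CCB1OC(C)(C)C(C)(C)O1 | intermediate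
24 | 19-lithio analogue of 20, 2-[(2E,7R,11S,14E,18E)-19-lithio-3,7,11,15-tetramethylicosa-2,14,18-trien-1-yl]-1,4-dimethoxy-3-methylnaphthalene (Li where I was, cis to C17'; the descriptor reads E only because Li ranks below CH3) | C/C([Li])=C/CC/C(C)=C/CC[C@@H](C)CCC[C@@H](C)CCC/C(C)=C/Cc1c(C)c(OC)c2ccccc2c1OC | intermediate
25 | lithium boronate complex: the boron of 23 additionally bound to C19' of the alkenyl group of 24, boron cis to C17' | [Li+].CC(C)=CCC/C(C)=C/CC/C(C)=C/CC/C(C)=C/CC[B-]1(OC(C)(C)C(C)(C)O1)/C(C)=C\CC/C(C)=C/CC[C@@H](C)CCC[C@@H](C)CCC/C(C)=C/Cc1c(C)c(OC)c2ccccc2c1OC | intermediate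
26 | (18'R,19'R)-18'-iodo-19'-(4,4,5,5-tetramethyl-1,3,2-dioxaborolan-2-yl) adduct with C20' on C19' anti to iodine, otherwise the skeleton of 27 (the 18'S,19'S face isomer forms alongside and gives the same olefin) | CC(C)=CCC/C(C)=C/CC/C(C)=C/CC/C(C)=C/CC[C@](C)(B1OC(C)(C)C(C)(C)O1)[C@H](I)CC/C(C)=C/CC[C@@H](C)CCC[C@@H](C)CCC/C(C)=C/Cc1c(C)c(OC)c2ccccc2c1OC | intermediate
27 | 1,4-dimethoxy-2-methyl-3-[(2E,7R,11S,14E,18E,22E,26E,30E)-3,7,11,15,19,23,27,31,35-nonamethylhexatriaconta-2,14,18,22,26,30,34-heptaen-1-yl]naphthalene | CC(C)=CCC/C(C)=C/CC/C(C)=C/CC/C(C)=C/CC/C(C)=C/CC/C(C)=C/CC[C@@H](C)CCC[C@@H](C)CCC/C(C)=C/Cc1c(C)c(OC)c2ccccc2c1OC | intermediate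
28 | 2-methyl-3-[(2E,7R,11S,14E,18E,22E,26E,30E)-3,7,11,15,19,23,27,31,35-nonamethylhexatriaconta-2,14,18,22,26,30,34-heptaen-1-yl]naphthalene-1,4-dione | CC(C)=CCC/C(C)=C/CC/C(C)=C/CC/C(C)=C/CC/C(C)=C/CC/C(C)=C/CC[C@@H](C)CCC[C@@H](C)CCC/C(C)=C/CC1=C(C)C(=O)c2ccccc2C1=O | target

**Step count and risks**

Total step count: 15. Longest linear sequence: 11 steps (steps 3, 4, 5, 6, 7, 8, 9, 10, 11, 14, 15, from 5 to 28).

Most likely to fail, first: step 14. The alkenyllithium may be lost by proton transfer from the doubly activated C1' methylene or by incomplete boronate formation, and a non-stereospecific opening of the iodonium ion would erode the 18'E geometry. The fallback forms the same bond by a palladium-catalysed coupling that proceeds with retention, so it needs the E-iodide. It sets out from 19 and 23. Aldehyde 19 is homologated with dimethyl (1-diazo-2-oxopropyl)phosphonate and K2CO3 in MeOH (Ohira–Bestmann reaction) to the terminal alkyne 2-[(2E,7R,11S,14E)-3,7,11,15-tetramethylnonadeca-2,14-dien-18-yn-1-yl]-1,4-dimethoxy-3-methylnaphthalene F1. This is C-methylated (n-BuLi, MeI, THF, −78 °C) to the 2-alkyne 2-[(2E,7R,11S,14E)-3,7,11,15-tetramethylicosa-2,14-dien-18-yn-1-yl]-1,4-dimethoxy-3-methylnaphthalene F2. Hydrozirconation with excess Cp2Zr(H)Cl under equilibrating conditions (THF, 50 °C), so that zirconium settles on the methyl-bearing carbon, followed by iodine should give the E-iodide 2-[(2E,7R,11S,14E,18E)-19-iodo-3,7,11,15-tetramethylicosa-2,14,18-trien-1-yl]-1,4-dimethoxy-3-methylnaphthalene F3. Boronic ester 23 is converted with KHF2 in MeOH/H2O into potassium trifluoro[(3E,7E,11E)-4,8,12,16-tetramethylheptadeca-3,7,11,15-tetraen-1-yl]borate F4. Suzuki–Miyaura coupling of F3 and F4 (PdCl2(dppf), Cs2CO3, toluene/H2O, 80 °C) then forms the C19'–C20' bond with retention and comes back to the route at 27.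

Second: step 11. The alpha-iodo ylide may decompose before it meets the enolisable aldehyde, and partial loss of kinetic control would lower the Z selectivity on which the geometry of step 14 depends. The fallback sets out from 19 and builds the Z-alkenyl halide by palladium catalysis instead of a Wittig reaction. Ramirez dibromo-olefination (CBr4, PPh3, CH2Cl2, 0 °C) should give 2-[(2E,7R,11S,14E)-19,19-dibromo-3,7,11,15-tetramethylnonadeca-2,14,18-trien-1-yl]-1,4-dimethoxy-3-methylnaphthalene F5. Trans-selective monomethylation (MeZnCl, PdCl2(DPEphos) cat., THF), which replaces only the bromine trans to the chain, should give the Z-bromide 2-[(2E,7R,11S,14E,18Z)-19-bromo-3,7,11,15-tetramethylicosa-2,14,18-trien-1-yl]-1,4-dimethoxy-3-methylnaphthalene F6. Bromine–lithium exchange on F6 (t-BuLi, 2 equiv, −78 °C) gives the same alkenyllithium, so the fallback comes back to the route at 24 inside step 14.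

Third: step 8. Competing allylic oxidation at the internal C2'=C3' olefin and over-oxidation of the product to the enal would cut the yield of a late intermediate. The fallback moves the oxidation to a stage where only one olefin is present and sets out from 13. Oxidation of 13 with catalytic SeO2 and t-BuOOH should give (2E,6S,10R)-2,6,10-trimethylpentadec-2-en-14-yn-1-ol F7. F7 is then carried as its aluminium alkoxide (one extra equivalent of AlMe3) through the zirconium-catalysed methylalumination and the zerovalent-nickel benzylation with 4 (NiCl2(PPh3)2 reduced with n-BuLi). After aqueous work-up this comes back to the route at 16.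

Further compounds
F1 | step 14 | 2-[(2E,7R,11S,14E)-3,7,11,15-tetramethylnonadeca-2,14-dien-18-yn-1-yl]-1,4-dimethoxy-3-methylnaphthalene | C#CCC/C(C)=C/CC[C@@H](C)CCC[C@@H](C)CCC/C(C)=C/Cc1c(C)c(OC)c2ccccc2c1OC
F2 | step 14 | 2-[(2E,7R,11S,14E)-3,7,11,15-tetramethylicosa-2,14-dien-18-yn-1-yl]-1,4-dimethoxy-3-methylnaphthalene | CC#CCC/C(C)=C/CC[C@@H](C)CCC[C@@H](C)CCC/C(C)=C/Cc1c(C)c(OC)c2ccccc2c1OC
F3 | step 14 | 2-[(2E,7R,11S,14E,18E)-19-iodo-3,7,11,15-tetramethylicosa-2,14,18-trien-1-yl]-1,4-dimethoxy-3-methylnaphthalene | C/C(I)=C\CC/C(C)=C/CC[C@@H](C)CCC[C@@H](C)CCC/C(C)=C/Cc1c(C)c(OC)c2ccccc2c1OC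
F4 | step 14 | potassium trifluoro[(3E,7E,11E)-4,8,12,16-tetramethylheptadeca-3,7,11,15-tetraen-1-yl]borate | [K+].CC(C)=CCC/C(C)=C/CC/C(C)=C/CC/C(C)=C/CC[B-](F)(F)F
F5 | step 11 | 2-[(2E,7R,11S,14E)-19,19-dibromo-3,7,11,15-tetramethylnonadeca-2,14,18-trien-1-yl]-1,4-dimethoxy-3-methylnaphthalene | BrC(Br)=CCC/C(C)=C/CC[C@@H](C)CCC[C@@H](C)CCC/C(C)=C/Cc1c(C)c(OC)c2ccccc2c1OC
F6 | step 11 | 2-[(2E,7R,11S,14E,18Z)-19-bromo-3,7,11,15-tetramethylicosa-2,14,18-trien-1-yl]-1,4-dimethoxy-3-methylnaphthalene | C/C(Br)=C/CC/C(C)=C/CC[C@@H](C)CCC[C@@H](C)CCC/C(C)=C/Cc1c(C)c(OC)c2ccccc2c1OC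
F7 | step 8 | (2E,6S,10R)-2,6,10-trimethylpentadec-2-en-14-yn-1-ol | OC/C(C)=C/CC[C@@H](C)CCC[C@@H](C)CCCC#C
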